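**Retrosynthetic overview**
1. Target 27 ⇐ desilylation and double angeloylation of diol 24; the cis-3,4-diol ⇐ OsO4 addition anti to the 5-oxygen; the 5-carbinol ⇐ CBS reduction of tricyclic enone 18.
2. Seven-membered ring (formed last) ⇐ intramolecular aldol condensation of keto aldehyde 14, then α′,α′-dimethylation.
3. Acetonyl arm ⇐ Wittig olefination and conjugate reduction at the cyclobutanone carbonyl of 10.
4. Cyclobutanone and six-membered ring (formed first, together) ⇐ intramolecular vinylketene–alkene [2+2] of acyclic acid 7, steered by its 5S silyloxy centre.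
5. Acid 7 ⇐ asymmetric vinylogous Mukaiyama aldol of 3-methylbut-2-enal with the silyl dienolate of ethyl 3-methylbut-2-enoate, then SeO2 allylic oxidation.

Assumption: tricyclic compounds carry the locants of the target named as a tricyclo[5.4.0.0^{2,8}]undecane (C1, C2, C7, C8 = four-membered ring; C3–C6 = four-carbon arm; C9–C11 = three-carbon bridge); TES = triethylsilyl, TBS = tert-butyldimethylsilyl; angelic acid is taken as commercially available.

**Route**

Step 1
Reactants: 1 ethyl 3-methylbut-2-enoate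
Product: 2 tert-butyl[(1-ethoxy-3-methylbuta-1,3-dien-1-yl)oxy]dimethylsilane (ketene-acetal geometry not controlled)
Conditions: LiN(i-Pr)2, THF, −78 °C; then TBSCl, DMPU, −78 °C → rt
Reagents that add atoms: tert-butyl(chloro)dimethylsilane CC(C)(C)[Si](C)(C)Cl
Why: γ-Deprotonation of the enoate and O-silylation give the cross-conjugated silyl dienolate (silyl ketene acetal formation); no stereocentre is made.

Step 2
Reactants: 2 silyl dienolate; 3 3-methylbut-2-enal
Product: 4 ethyl (2E,5S)-5-hydroxy-3,7-dimethylocta-2,6-dienoate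
Conditions: SiCl4 (1.1 equiv), (S,S)-binaphthyldiamine-derived bisphosphoramide (Denmark catalyst, 2 mol %), i-Pr2NEt (cat.), CH2Cl2, −78 °C; aq. NaHCO3/KF
Reagents that add atoms: none
Why: Catalytic enantioselective vinylogous Mukaiyama aldol (Lewis-base-activated SiCl4) gives γ-attack only and the E-enoate; the catalyst antipode that directs Si-face addition to the aldehyde (taken here as S,S) sets C5 as S.

Step 3
Reactants: 4 ethyl (2E,5S)-5-hydroxy-3,7-dimethylocta-2,6-dienoate
Product: 5 ethyl (2E,5S,6E)-5,8-dihydroxy-3,7-dimethylocta-2,6-dienoate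
Conditions: SeO2 (20 mol %), t-BuOOH, salicylic acid (cat.), CH2Cl2, 0 °C → rt
Reagents that add atoms: selenium dioxide O=[Se]=O; tert-butyl hydroperoxide CC(C)(C)OO
Why: Sharpless SeO2 allylic oxidation (ene reaction, then [2,3]-shift) hydroxylates only the E-methyl of the electron-rich trisubstituted alkene, which fixes the 6E geometry; the conjugated alkene is inert.

Step 4
Reactants: 5 ethyl (2E,5S,6E)-5,8-dihydroxy-3,7-dimethylocta-2,6-dienoate
Product: 6 ethyl (2E,5S,6E)-3,7-dimethyl-5,8-bis(triethylsilyloxy)octa-2,6-dienoate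
Conditions: Et3SiCl, imidazole, DMAP (cat.), CH2Cl2, 0 °C
Reagents that add atoms: chlorotriethylsilane CC[Si](CC)(CC)Cl
Why: Standard silylation of both alcohols gives a primary and a secondary TES ether that can later be told apart.

Step 5
Reactants: 6 ethyl (2E,5S,6E)-3,7-dimethyl-5,8-bis(triethylsilyloxy)octa-2,6-dienoate
Product: 7 (2E,5S,6E)-3,7-dimethyl-5,8-bis(triethylsilyloxy)octa-2,6-dienoic acid
Conditions: LiOH, THF/MeOH/H2O, rt; then cold 0.5 M HCl to pH 4
Reagents that add atoms: lithium hydroxide [Li+].[OH-]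
Why: Saponification of the ethyl ester; the 2E acid cannot lactonise and the TES ethers survive brief cold acidification.

Step 6
Reactants: 7 (2E,5S,6E)-3,7-dimethyl-5,8-bis(triethylsilyloxy)octa-2,6-dienoic acid
Product: 10 (1R,4S,5R,7R)-7-methyl-2-methylidene-4-(triethylsilyloxy)-7-[(triethylsilyloxy)methyl]bicyclo[3.1.1]heptan-6-one, via acid chloride 8 (not isolated), via vinylketene 9 (not isolated)
Conditions: 1-chloro-N,N,2-trimethylprop-1-en-1-amine, CH2Cl2, 0 °C; then slow addition to Et3N, toluene, 110 °C (0.005 M)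
Reagents that add atoms: none
Why: 1,4-Dehydrochlorination gives the vinylketene, and the intramolecular ketene–alkene [2+2] (Snider-type) forms the cyclobutanone and the six-membered ring at once; the ketene carbonyl carbon bonds to the CH alkene carbon and the α-carbon to the fully substituted one (bridged mode), the 6E geometry is carried over suprafacially (7-methyl syn to the C2–C4 bridge), and with the tether on the reacting face the silyloxy group takes the in-plane outside position while C5–H faces the cis-methyl (allylic 1,3-strain), so 5S gives the 1R,5R,7R cage.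

Step 7
Reactants: 10 bicyclic cyclobutanone; 11 1-(triphenyl-λ5-phosphanylidene)propan-2-one
Product: 12 1-[7-methyl-2-methylidene-4-(triethylsilyloxy)-7-[(triethylsilyloxy)methyl]bicyclo[3.1.1]heptan-6-ylidene]propan-2-one (ring centres as in 10; alkene geometry not controlled)
Conditions: toluene, 110 °C
Reagents that add atoms: none
Why: Wittig olefination of a strained, non-enolisable cyclobutanone with a stabilised ylide; both alkene isomers converge in the next step.

Step 8
Reactants: 12 exocyclic enone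
Product: 13 1-[7-methyl-2-methylidene-4-(triethylsilyloxy)-7-[(triethylsilyloxy)methyl]bicyclo[3.1.1]heptan-6-yl]propan-2-one (ring centres as in 10; C6–H syn to the C2–C4 bridge, acetonyl arm cis to the C7 silyloxymethyl arm)
Conditions: Cu(OAc)2·H2O (5 mol %), 1,2-bis(diphenylphosphino)benzene (5 mol %), PhMe2SiH, t-BuOH, toluene, rt
Reagents that add atoms: none
Why: Catalytic copper hydride conjugate reduction (Stryker-type) leaves the isolated alkene alone; hydride reaches C6 only from the face syn to the three-carbon bridge because the other face is blocked by the C7 silyloxymethyl arm, so the acetonyl arm ends up cis to that arm.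

Step 9
Reactants: 13 methyl ketone
Product: 14 7-methyl-2-methylidene-6-(2-oxopropyl)-4-(triethylsilyloxy)bicyclo[3.1.1]heptane-7-carbaldehyde (configuration as in 13)
Conditions: (COCl)2, DMSO, CH2Cl2, −78 °C; Et3N, −78 → 0 °C
Reagents that add atoms: none
Why: Under Swern conditions a primary TES ether is cleaved and oxidised directly to the aldehyde while the secondary TES ether survives.

Step 10
Reactants: 14 keto aldehyde
Product: 16 2-methyl-9-methylidene-11-(triethylsilyloxy)tricyclo[5.4.0.0^{2,8}]undec-3-en-5-one (cage as in the target; 11-silyloxy on the C7 side), via aldol adduct 15 (not isolated)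
Conditions: KOt-Bu (0.3 equiv), THF/t-BuOH, 0 °C → rt
Reagents that add atoms: none
Why: Intramolecular aldol condensation: the methyl-ketone enolate adds to the non-enolisable aldehyde held close by the cis-1,3 arrangement on the cyclobutane, and E1cB dehydration gives the seven-membered enone; the competing aldol through the CH2 carbon would give a strained bicyclo[2.1.1]hexane, cannot dehydrate and reverts.

Step 11
Reactants: 16 tricyclic enone
Product: 18 2,6,6-trimethyl-9-methylidene-11-(triethylsilyloxy)tricyclo[5.4.0.0^{2,8}]undec-3-en-5-one, via monomethyl enone 17 (not isolated)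
Conditions: KOt-Bu (3 equiv), MeI (6 equiv), THF/t-BuOH, 0 °C → rt
Reagents that add atoms: iodomethane CI
Why: Exhaustive α′-methylation of the enone; C6 is the only enolisable position (C2 is quaternary) and no stereocentre is made.

Step 12
Reactants: 18 gem-dimethyl enone
Product: 19 (5R)-2,6,6-trimethyl-9-methylidene-11-(triethylsilyloxy)tricyclo[5.4.0.0^{2,8}]undec-3-en-5-ol (5-OH on the C8 side of the seven-membered ring)
Conditions: (S)-2-methyl-CBS-oxazaborolidine (0.5 equiv), catecholborane, toluene, −78 °C; MeOH, aq. NaOH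
Reagents that add atoms: none
Why: Corey–Bakshi–Shibata reduction under reagent control, needed because the two faces of the C5 ketone differ only through the remote C9–C11 bridge; with the quaternary C6 as the large group and the vinyl CH as the small one, the S catalyst delivers hydride on the C1-side face and gives the 5R alcohol, and catecholborane does not hydroborate the exocyclic alkene at −78 °C.

Step 13
Reactants: 19 allylic alcohol
Product: 20 5-(tert-butyldimethylsilyloxy)-2,6,6-trimethyl-9-methylidene-11-(triethylsilyloxy)tricyclo[5.4.0.0^{2,8}]undec-3-ene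
Conditions: TBSOTf, 2,6-lutidine, CH2Cl2, 0 °C
Reagents that add atoms: tert-butyldimethylsilyl trifluoromethanesulfonate CC(C)(C)[Si](C)(C)OS(=O)(=O)C(F)(F)F
Why: Silylation masks the 5-OH so that only the later 3,4-diol is acylated, and the bulky ether reinforces anti attack in the dihydroxylation.

Step 14
Reactants: 20 bis-silyl ether
Product: 21 5-(tert-butyldimethylsilyloxy)-2,6,6-trimethyl-9-methylidenetricyclo[5.4.0.0^{2,8}]undec-3-en-11-ol
Conditions: PPTS (cat.), MeOH/CH2Cl2, 0 °C → rt
Reagents that add atoms: none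
Why: Acid-catalysed methanolysis removes the secondary TES ether; the neopentyl TBS ether is far slower.

Step 15
Reactants: 21 C11 alcohol
Product: 23 5-(tert-butyldimethylsilyloxy)-2,6,6,9-tetramethyltricyclo[5.4.0.0^{2,8}]undeca-3,9-dien-11-one, via deconjugated ketone 22 (not isolated)
Conditions: Dess–Martin periodinane, NaHCO3, CH2Cl2, rt; then DBU (cat.), rt
Reagents that add atoms: none
Why: Dess–Martin oxidation, then base-mediated migration of the exocyclic alkene into conjugation; the bridgehead α-hydrogen cannot enolise, so nothing epimerises.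

Step 16
Reactants: 23 dienone
Product: 24 5-(tert-butyldimethylsilyloxy)-3,4-dihydroxy-2,6,6,9-tetramethyltricyclo[5.4.0.0^{2,8}]undec-9-en-11-one (3-OH and 4-OH cis, on the C1 side, trans to the 5-oxygen)
Conditions: OsO4 (5 mol %), NMO, acetone/H2O, rt
Reagents that add atoms: osmium tetroxide O=[Os](=O)(=O)=O; 4-methylmorpholine N-oxide C[N+]1([O-])CCOCC1; water O
Why: Upjohn dihydroxylation; OsO4 adds syn to the cis-disubstituted alkene from the face anti to the allylic silyloxy group (Kishi rule), setting C3 and C4, and the electron-poor, hindered enone alkene is left.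

Step 17
Reactants: 24 diol; 25 angelic acid [(2Z)-2-methylbut-2-enoic acid]
Product: 26 5-O-TBS ether of the target, 5-(tert-butyldimethylsilyloxy)-2,6,6,9-tetramethyl-11-oxotricyclo[5.4.0.0^{2,8}]undec-9-ene-3,4-diyl bis[(2Z)-2-methylbut-2-enoate]
Conditions: 25 (6 equiv), 2,4,6-trichlorobenzoyl chloride, Et3N, toluene, rt; then 24, 80 °C
Reagents that add atoms: none
Why: Greene's variant of the Yamaguchi esterification: the mixed anhydride acylates both hindered secondary hydroxyls without DMAP, which avoids Z-to-E isomerisation to the tiglate.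

Step 18
Reactants: 26 silyl ether
Product: 27 target, (1R,2R,3S,4R,5S,7S,8R)-5-hydroxy-2,6,6,9-tetramethyl-11-oxotricyclo[5.4.0.0^{2,8}]undec-9-ene-3,4-diyl bis[(2Z)-2-methylbut-2-enoate]
Conditions: HF·pyridine, pyridine/THF, 0 °C → rt
Reagents that add atoms: none
Why: Fluoride-mediated desilylation under mildly acidic conditions frees the 5-OH without acyl migration or angelate isomerisation.

**Compound list**
1 | ethyl 3-methylbut-2-enoate | CCOC(=O)C=C(C)C | starting material
2 | tert-butyl[(1-ethoxy-3-methylbuta-1,3-dien-1-yl)oxy]dimethylsilane | CCOC(O[Si](C)(C)C(C)(C)C)=CC(C)=C | intermediate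
3 | 3-methylbut-2-enal | CC(C)=CC=O | starting material
4 | ethyl (2E,5S)-5-hydroxy-3,7-dimethylocta-2,6-dienoate | CCOC(=O)/C=C(\C)C[C@H](O)C=C(C)C | intermediate
5 | ethyl (2E,5S,6E)-5,8-dihydroxy-3,7-dimethylocta-2,6-dienoate | CCOC(=O)/C=C(\C)C[C@H](O)/C=C(\C)CO | intermediate
6 | ethyl (2E,5S,6E)-3,7-dimethyl-5,8-bis(triethylsilyloxy)octa-2,6-dienoate | CCOC(=O)/C=C(\C)C[C@H](O[Si](CC)(CC)CC)/C=C(\C)CO[Si](CC)(CC)CC | intermediate
7 | (2E,5S,6E)-3,7-dimethyl-5,8-bis(triethylsilyloxy)octa-2,6-dienoic acid | OC(=O)/C=C(\C)C[C@H](O[Si](CC)(CC)CC)/C=C(\C)CO[Si](CC)(CC)CC | intermediate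
8 | (2E,5S,6E)-3,7-dimethyl-5,8-bis(triethylsilyloxy)octa-2,6-dienoyl chloride | ClC(=O)/C=C(\C)C[C@H](O[Si](CC)(CC)CC)/C=C(\C)CO[Si](CC)(CC)CC | intermediate
9 | (5S,6E)-7-methyl-3-methylidene-5,8-bis(triethylsilyloxy)octa-1,6-dien-1-one (vinylketene) | O=C=CC(=C)C[C@H](O[Si](CC)(CC)CC)/C=C(\C)CO[Si](CC)(CC)CC | intermediate
10 | (1R,4S,5R,7R)-7-methyl-2-methylidene-4-(triethylsilyloxy)-7-[(triethylsilyloxy)methyl]bicyclo[3.1.1]heptan-6-one | O=C1[C@@H]2C(=C)C[C@H](O[Si](CC)(CC)CC)[C@H]1[C@]2(C)CO[Si](CC)(CC)CC | intermediate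
11 | 1-(triphenyl-λ5-phosphanylidene)propan-2-one | CC(=O)C=P(c1ccccc1)(c1ccccc1)c1ccccc1 | starting material
12 | 1-[7-methyl-2-methylidene-4-(triethylsilyloxy)-7-[(triethylsilyloxy)methyl]bicyclo[3.1.1]heptan-6-ylidene]propan-2-one | CC(=O)C=C1[C@@H]2C(=C)C[C@H](O[Si](CC)(CC)CC)[C@H]1[C@]2(C)CO[Si](CC)(CC)CC | intermediate
13 | 1-[7-methyl-2-methylidene-4-(triethylsilyloxy)-7-[(triethylsilyloxy)methyl]bicyclo[3.1.1]heptan-6-yl]propan-2-one | CC(=O)C[C@H]1[C@@H]2C(=C)C[C@H](O[Si](CC)(CC)CC)[C@H]1[C@]2(C)CO[Si](CC)(CC)CC | intermediate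
14 | 7-methyl-2-methylidene-6-(2-oxopropyl)-4-(triethylsilyloxy)bicyclo[3.1.1]heptane-7-carbaldehyde | CC(=O)C[C@H]1[C@@H]2C(=C)C[C@H](O[Si](CC)(CC)CC)[C@H]1[C@]2(C)C=O | intermediate
15 | 3-hydroxy-2-methyl-9-methylidene-11-(triethylsilyloxy)tricyclo[5.4.0.0^{2,8}]undecan-5-one (C3 configuration open) | O=C1C[C@@H]2[C@H]3[C@@H](O[Si](CC)(CC)CC)CC(=C)[C@@H]2[C@@]3(C)C(O)C1 | intermediate
16 | 2-methyl-9-methylidene-11-(triethylsilyloxy)tricyclo[5.4.0.0^{2,8}]undec-3-en-5-one | O=C1C[C@@H]2[C@H]3[C@@H](O[Si](CC)(CC)CC)CC(=C)[C@@H]2[C@@]3(C)C=C1 | intermediate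
17 | 2,6-dimethyl-9-methylidene-11-(triethylsilyloxy)tricyclo[5.4.0.0^{2,8}]undec-3-en-5-one (C6 configuration open) | O=C1C(C)[C@@H]2[C@H]3[C@@H](O[Si](CC)(CC)CC)CC(=C)[C@@H]2[C@@]3(C)C=C1 | intermediate
18 | 2,6,6-trimethyl-9-methylidene-11-(triethylsilyloxy)tricyclo[5.4.0.0^{2,8}]undec-3-en-5-one | O=C1C(C)(C)[C@@H]2[C@H]3[C@@H](O[Si](CC)(CC)CC)CC(=C)[C@@H]2[C@@]3(C)C=C1 | intermediate
19 | (5R)-2,6,6-trimethyl-9-methylidene-11-(triethylsilyloxy)tricyclo[5.4.0.0^{2,8}]undec-3-en-5-ol | O[C@H]1C(C)(C)[C@@H]2[C@H]3[C@@H](O[Si](CC)(CC)CC)CC(=C)[C@@H]2[C@@]3(C)C=C1 | intermediate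
20 | 5-(tert-butyldimethylsilyloxy)-2,6,6-trimethyl-9-methylidene-11-(triethylsilyloxy)tricyclo[5.4.0.0^{2,8}]undec-3-ene | CC(C)(C)[Si](C)(C)O[C@H]1C(C)(C)[C@@H]2[C@H]3[C@@H](O[Si](CC)(CC)CC)CC(=C)[C@@H]2[C@@]3(C)C=C1 | intermediate
21 | 5-(tert-butyldimethylsilyloxy)-2,6,6-trimethyl-9-methylidenetricyclo[5.4.0.0^{2,8}]undec-3-en-11-ol | CC(C)(C)[Si](C)(C)O[C@H]1C(C)(C)[C@@H]2[C@H]3[C@@H](O)CC(=C)[C@@H]2[C@@]3(C)C=C1 | intermediate
22 | 5-(tert-butyldimethylsilyloxy)-2,6,6-trimethyl-9-methylidenetricyclo[5.4.0.0^{2,8}]undec-3-en-11-one | CC(C)(C)[Si](C)(C)O[C@H]1C(C)(C)[C@@H]2[C@H]3C(=O)CC(=C)[C@@H]2[C@@]3(C)C=C1 | intermediate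
23 | 5-(tert-butyldimethylsilyloxy)-2,6,6,9-tetramethyltricyclo[5.4.0.0^{2,8}]undeca-3,9-dien-11-one | CC(C)(C)[Si](C)(C)O[C@H]1C(C)(C)[C@@H]2[C@H]3C(=O)C=C(C)[C@@H]2[C@@]3(C)C=C1 | intermediate
24 | 5-(tert-butyldimethylsilyloxy)-3,4-dihydroxy-2,6,6,9-tetramethyltricyclo[5.4.0.0^{2,8}]undec-9-en-11-one | CC(C)(C)[Si](C)(C)O[C@H]1C(C)(C)[C@@H]2[C@H]3C(=O)C=C(C)[C@@H]2[C@@]3(C)[C@H](O)[C@@H]1O | intermediate
25 | angelic acid, (2Z)-2-methylbut-2-enoic acid | C/C=C(/C)C(=O)O | starting material
26 | 5-(tert-butyldimethylsilyloxy)-2,6,6,9-tetramethyl-11-oxotricyclo[5.4.0.0^{2,8}]undec-9-ene-3,4-diyl bis[(2Z)-2-methylbut-2-enoate] | C/C=C(/C)C(=O)O[C@@H]1[C@@H](O[Si](C)(C)C(C)(C)C)C(C)(C)[C@@H]2[C@H]3C(=O)C=C(C)[C@@H]2[C@@]3(C)[C@@H]1OC(=O)/C(C)=C\C | intermediate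
27 | (1R,2R,3S,4R,5S,7S,8R)-5-hydroxy-2,6,6,9-tetramethyl-11-oxotricyclo[5.4.0.0^{2,8}]undec-9-ene-3,4-diyl bis[(2Z)-2-methylbut-2-enoate] (CNP0336239.1) | C/C=C(/C)C(=O)O[C@@H]1[C@@H](O)C(C)(C)[C@@H]2[C@H]3C(=O)C=C(C)[C@@H]2[C@@]3(C)[C@@H]1OC(=O)/C(C)=C\C | target

**Step count and risk**
Total steps: 18. Longest linear sequence: 18 (1 → 27; compounds 3, 11 and 25 enter directly).

Steps most likely to fail:

Step 6 (ketene [2+2]). The two allylic silyloxy groups make the alkene less nucleophilic, and the conjugated acid chloride can be deprotonated at the wrong γ-position or lactonise. The fallback sets out from ester 6: deconjugation with LiN(i-Pr)2/HMPA and kinetic α-protonation gives ethyl (5S,6E)-7-methyl-3-methylidene-5,8-bis(triethylsilyloxy)oct-6-enoate F1, LiOH gives the β,γ-unsaturated acid F2, and the chloro-enamine reagent gives the acid chloride F3. Ordinary α-dehydrochlorination of this with Et3N in toluene at 80 °C makes the same vinylketene regiospecifically and under milder conditions, so the route is rejoined at 9 and hence 10.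

Step 12 (CBS reduction). Which flank of the ketone acts as the large group is not secure, so the facial sense or the ratio may be poor. The fallback sets out from 18 and gives up reagent control: NaBH4/CeCl3·7H2O gives 19 together with its C5-epimeric allylic alcohol F4. These are diastereomers and are separated by chromatography, F4 is oxidised back to 18 with MnO2 and recycled, and the route is rejoined at 19.

Step 17 (double angeloylation). The C3 hydroxyl is neopentylic and the angelate can isomerise under forcing conditions. The fallback sets out from diol 24 and builds the Z-alkenes after acylation: coupling with 2-[bis(2,2,2-trifluoroethoxy)phosphoryl]propanoic acid (N,N′-dicyclohexylcarbodiimide, DMAP) gives the bis(phosphonopropanoate) F5. Still–Gennari olefination of F5 with acetaldehyde (KN(SiMe3)2, 18-crown-6, THF, −78 °C) forms both (2Z)-2-methylbut-2-enoates and rejoins the route at 26.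

**Further compounds**
F1 | step 6 | ethyl (5S,6E)-7-methyl-3-methylidene-5,8-bis(triethylsilyloxy)oct-6-enoate | CCOC(=O)CC(=C)C[C@H](O[Si](CC)(CC)CC)/C=C(\C)CO[Si](CC)(CC)CC
F2 | step 6 | (5S,6E)-7-methyl-3-methylidene-5,8-bis(triethylsilyloxy)oct-6-enoic acid | OC(=O)CC(=C)C[C@H](O[Si](CC)(CC)CC)/C=C(\C)CO[Si](CC)(CC)CC
F3 | step 6 | (5S,6E)-7-methyl-3-methylidene-5,8-bis(triethylsilyloxy)oct-6-enoyl chloride | ClC(=O)CC(=C)C[C@H](O[Si](CC)(CC)CC)/C=C(\C)CO[Si](CC)(CC)CC
F4 | step 12 | (5S)-2,6,6-trimethyl-9-methylidene-11-(triethylsilyloxy)tricyclo[5.4.0.0^{2,8}]undec-3-en-5-ol (C5 epimer of 19) | O[C@@H]1C(C)(C)[C@@H]2[C@H]3[C@@H](O[Si](CC)(CC)CC)CC(=C)[C@@H]2[C@@]3(C)C=C1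
F5 | step 17 | 5-(tert-butyldimethylsilyloxy)-2,6,6,9-tetramethyl-11-oxotricyclo[5.4.0.0^{2,8}]undec-9-ene-3,4-diyl bis{2-[bis(2,2,2-trifluoroethoxy)phosphoryl]propanoate} | CC(C(=O)O[C@@H]1[C@@H](O[Si](C)(C)C(C)(C)C)C(C)(C)[C@@H]2[C@H]3C(=O)C=C(C)[C@@H]2[C@@]3(C)[C@@H]1OC(=O)C(C)P(=O)(OCC(F)(F)F)OCC(F)(F)F)P(=O)(OCC(F)(F)F)OCC(F)(F)F
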